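Percentages of solid substrate left turn into millimolar dissolved once the part that has left is multiplied by the charge.

| flask | solid substrate | partner | remark | time |
|---|---|---|---|---|
| north-east | 28 mM | 0.95 equiv | run made earlier |  |
| east | 44 mM | 0.95 equiv | run made earlier |  |
| flask | 20 mM | 0.950 equiv |  | 2.0 h |

| run | time / h | solid substrate / % | single product / % | starting material / % |
|---|---|---|---|---|
| north-east | 0.133 | 91.5 | 1.2 | 5.2 |
| north-east | 0.333 | 84.4 | 2.4 | 9.2 |
| north-east | 0.667 | 68.7 | 8.4 | 11.0 |
| north-east | 1.00 | 55.9 | 12.4 | 14.3 |
| north-east | 1.33 | 44.0 | 13.7 | 15.6 |
| north-east | 2.00 | 24.1 | 17.5 | 22.4 |
| north-east | 2.50 | 13.0 | 20.5 | 30.9 |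
| east | 0.200 | 91.8 | 2.6 | 3.2 |
| east | 0.333 | 89.2 | 3.1 | 4.1 |
| east | 0.417 | 88.5 | 2.9 | 4.7 |
| east | 0.667 | 79.2 | 5.5 | 5.5 |
| east | 1.00 | 71.8 | 6.9 | 6.7 |
| east | 1.50 | 58.4 | 7.9 | 9.4 |
| east | 2.50 | 36.2 | 11.9 | 15.0 |

(standard deviation of a reading: 1 percentage point)

- solid substrate is a solid; its amount is given per volume of the solution
- what may be going on: starting material + partner -> single product + by-product; starting material + partner -> other mono adduct + by-product; partner + single product -> double product + by-product; partner + other mono adduct -> double product + by-product; solid substrate <-> starting material
- at the start none of the solid substrate is in solution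
- what has only dissolved of solid substrate counts as not reacted
- starting material means what is dissolved; the solid is not counted in it
- the reaction counts as stopped when no species that holds the solid substrate changes by six tenths of a point or more over the second half of the time

* why nothing more happens at 2.0 h, or that something still does (for what has run out or reacted, a solid counts together with what of it has only dissolved) (forward and back rates have come level / it is still moving / the partner has run out first / all of the solid substrate has reacted)
* part of the solid substrate that has turned into other species by 2.0 h (what has only dissolved does not count)
* the single product standing at 2.0 h, as a percentage of the solid substrate charged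
* the starting material standing at 2.0 h, as a percentage of the solid substrate charged

Read at 1.00 h, the north-east column shows 55.9 % of the solid left and the east column 71.8 %, which looks far apart. In concentration, however, the north-east run has lost 12.3 mM and the east run 12.4 mM. So in these two runs the solid leaves at a pace that does not follow the charge (zero order in the solid).

The last east row gives 11.2 mM h⁻¹ as the dissolving rate, the mM of solid substrate entering solution per hour. While that rate holds, the fraction of solid left is one minus rate times time over charge. But the last two north-east rows lose only 6.22 mM h⁻¹, which is slower than that rate, so in the north-east run the rate reads too high once the solid is down to 6.75 mM.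

At the dissolving rate, the new flask's 20 mM lasts 1.79 h, shorter than 2.0 h. But the reckoning made here lets the flask's solid fall at that rate only down to 6.75 mM, which takes 1.18 h, and at the slower north-east pace after that, so the fraction left at 2.0 h comes to 8.26 %, and the flask is expected to be still moving. Taking over the north-east share converted at its last reading, 56.1 %, and subtracting that remainder leaves about 35.6 % as starting material in this flask.

The forecast says it is still moving, conversion 54 %, single product 21 %, starting material 32 %; its own reckoning of the dissolving from this charge “leaves roughly 14% undissolved at 2 h”.

The flask gives: it is still moving, conversion 57.7 %, single product 23.5 %, starting material 39.7 %.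

    starting material + partner → single product + by-product (k = 1.70 M⁻¹ min⁻¹)
    starting material + partner → other mono adduct + by-product (k = 0.600 M⁻¹ min⁻¹)
    partner + single product → double product + by-product (k = 1.50 M⁻¹ min⁻¹)
    partner + other mono adduct → double product + by-product (k = 0.900 M⁻¹ min⁻¹)
    solid substrate ⇌ starting material, rate k5*(cs5 - [starting material]) while solid is left; crystals form when [starting material] > cs5 (solubility = 13.0 mM, k = 0.0200 min⁻¹)

The flask holds 2.56 % of its solid at 2.00 h, and its starting material stands 7.7 percentage points above the forecast. Over 2.0 h this flask's solid left at 9.74 mM h⁻¹ on average, which is below the dissolving rate. A neighbouring flask charged with 50 mM of solid substrate, at the same equivalents and time, lasts 4.46 h at the dissolving rate, so its fraction left reckons to 55.2 %. That neighbour holds 50.6 % of its solid at 2.00 h.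

(The numbers in the tables are simulated for an exercise; the scatter is artificial.)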